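(The earlier runs and the new flask are calculated with made-up constants; noise was put on by code.)

A small charge of starting material sat under a held gas phase, and I was asked what it had become at a later time.

the same everywhere: gas phase 0.11 mM (held); catalyst 50 µM
- birch: starting material 0.0010 M; protic impurity 0.020 mM; the very flask that is asked about, followed so far
- larch: starting material 0.0015 M; protic impurity 0.020 mM; run made earlier
- flask: starting material 0.0010 M; protic impurity 0.0200 mM; time 2.5 min

| run | time / s | product / % |
|---|---|---|
| birch | 10.0 | 6.2 |
| birch | 20.0 | 11.1 |
| birch | 30.0 | 16.6 |
| birch | 40.0 | 21.3 |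
| birch | 50.0 | 28.0 |
| birch | 60.0 | 32.4 |
| birch | 80.0 | 41.4 |
| larch | 10.0 | 6.7 |
| larch | 12.0 | 5.8 |
| larch | 20.0 | 11.5 |
| larch | 30.0 | 15.5 |
| larch | 50.0 | 25.6 |
| larch | 60.0 | 28.0 |
| larch | 120 | 54.7 |

(standard deviation of a reading: 1 percentage point)

- at the start none of the gas phase is in solution

- winter: doubling the saturation concentration of gas phase, all else as stated
- dawn: doubling the amount of catalyst, all else as stated
- dusk: doubling the transfer coefficient of the gas phase, all else as stated

1. the product standing at 2.5 min, as a percentage of the starting material charged
2. the change that raises the amount of product at 2.5 min, in percent of the starting material charged most ("none" if none brings more than 2 percentage points) (winter / dawn / dusk / none)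
3. amount of product at 2.5 min, in percent of the starting material charged, after winter

I worked with the fraction left, not the fraction made. The last birch reading gave 0.401 min⁻¹ as the logarithm of charge over remainder, divided by time. The last larch reading gave 0.396 min⁻¹, though larch was charged with 0.0015 M against 0.0010 M. So I took their mean, 0.398 min⁻¹, as the left-constant, the share of what remains that is lost per unit time. I read it as a pseudo-first-order constant.

Then I drew the curve for birch. By my reckoning it left the origin at 6.64 µM s⁻¹. At 104 s it crossed half of the charge. Its knee, one reciprocal constant along, came at 151 s, and from there I expected it to bend towards the full charge. At 2.5 min I reckoned 63.1% of product. If winter doubled the constant, I reckoned 86.4%. Dawn gave me the same figure under the same assumption, so my reckoning could not part them.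

The forecast said 72%, “Allowing for some fall-off as starting material depletes”. It named winter and gave 94% after it. Both figures stood above mine.

The flask gave 64.5%. Winter gained 24 percentage points, against 21 points for dawn and 4.2 points for dusk, and it reached 88.2%.

    gas phase ⇌ dissolved gas, rate k1*(csat - [dissolved gas]) (kL = 0.253 s⁻¹)
    starting material + dissolved gas + catalyst → catalyst + product (k = 3.96 × 10⁶ M⁻² s⁻¹)
    dissolved gas → decomposed reagent (k = 0.00738 s⁻¹)
    starting material ⇌ dormant form (K = 1.47, k = 0.257 s⁻¹)
    dissolved gas + protic impurity → quenched reagent (k = 201 M⁻¹ s⁻¹)

The neighbour carried 8.5 × 10⁻⁵ M of catalyst against 50 µM. I scaled the left-constant with the catalyst, to 0.677 min⁻¹. Over 2.5 min I reckoned 18.4% of the charge unconverted and 81.6% as product. The neighbour held 80.8% of product, with 7.43% as starting material and 11.8% as dormant form.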